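**Retrosynthetic overview**
The strategy reads ring A as a masked furan. The sequence N1–C2(CH3)–C3(O)–C4–C4a–C8a is what a 2-(1-aminoethyl)furan gives on oxidative ring expansion: C3, C4, C4a and C8a are the four furan carbons, and C4a–C8a is the bond shared with ring B.
The target therefore goes back, through an invertive esterification at C3 and three face-selective reductions (C8a, C4a, C3), to a bicyclic 8a-hydroxy enone, and from there to a Boc-protected (R)-1-(tetrahydrobenzofuran-2-yl)ethylamine.
The C2–N unit comes from C2-lithiation and acetylation of the furan followed by a sulfinamide-controlled ketimine reduction. The C5 chain comes from a B-alkyl Suzuki coupling of the enol triflate of 6,7-dihydrobenzofuran-4(5H)-one with a side chain made from (R)-1,2-epoxypentane, followed by asymmetric hydrogenation.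
Ring order: ring B is bought already fused to the furan, and ring A is made last, out of the furan itself.
Key step: step 11

Remark on locants: benzofuran numbering is used for 5–18 and the quinoline numbering of the target from 19 on. "Top face" is the face that carries the C2 methyl group.
Assumption: the sense of induction in step 5 is taken from 1-alkyl-3,4-dihydronaphthalenes, which behave as Z-type olefins. On that basis the (R) ligand is expected to give 4R. Both ligand antipodes can be bought, so the other one is used if a test run shows the reverse sense.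

Step 1
Reactants: 1 (R)-1,2-epoxypentane; 2 allylmagnesium bromide
Product: 3 (4R)-oct-7-en-4-ol
Conditions: CuI (10 mol %), THF, −40 to 0 °C; aqueous work-up
Reagents that add atoms: none
Why: Copper-catalysed Grignard opening of a monosubstituted epoxide is an SN2 attack at the unhindered CH2, so the carbinol carbon (the future C5') is not touched and stays R.

Step 2
Reactants: 3 (4R)-oct-7-en-4-ol
Product: 4 tert-butyl[(4R)-oct-7-en-4-yloxy]diphenylsilane
Conditions: TBDPSCl, imidazole, DMF, rt
Reagents that add atoms: tert-butylchlorodiphenylsilane, CC(C)(C)[Si](Cl)(c1ccccc1)c1ccccc1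
Why: Imidazole-promoted silylation of a secondary alcohol, with TBDPS chosen because it must outlast n-BuLi, methanolic HCl, BF3·OEt2 and hydrogenation before fluoride removes it.

Step 3
Reactants: 5 6,7-dihydro-1-benzofuran-4(5H)-one
Product: 7 6,7-dihydro-1-benzofuran-4-yl trifluoromethanesulfonate, via lithium enolate 6 (not isolated)
Conditions: LiN(SiMe3)2, THF, −78 °C; PhNTf2, −78 to 0 °C
Reagents that add atoms: N-phenylbis(trifluoromethanesulfonimide), O=S(=O)(N(c1ccccc1)S(=O)(=O)C(F)(F)F)C(F)(F)F; LiN(SiMe3)2, [Li]N([Si](C)(C)C)[Si](C)(C)C (its lithium stays in 6 only)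
Why: Enol triflate formation, in which the ketone can be deprotonated only at C5 because its other α-carbon is furan C3a, and the lithium enolate is then O-sulfonylated by PhNTf2.

Step 4
Reactants: 4 tert-butyl[(4R)-oct-7-en-4-yloxy]diphenylsilane; 7 6,7-dihydro-1-benzofuran-4-yl trifluoromethanesulfonate
Product: 9 4-[(5R)-5-(tert-butyldiphenylsilyloxy)octyl]-6,7-dihydro-1-benzofuran, via B-alkyl-9-BBN 8 (not isolated)
Conditions: 4, 9-BBN-H, THF, 0 °C to rt; then 7, PdCl2(dppf) (5 mol %), aq K3PO4, THF/DMF, 50 °C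
Reagents that add atoms: 9-borabicyclo[3.3.1]nonane, C1CC2CCCC(C1)B2 (its boron and carbon atoms stay in 8 only)
Why: B-alkyl Suzuki–Miyaura coupling, in which 9-BBN-H adds anti-Markovnikov to the terminal alkene and the phosphate-activated borane passes its primary alkyl group to the alkenylpalladium species formed by oxidative addition of zerovalent palladium to 7, with dppf holding back β-hydride elimination.

Step 5
Reactants: 9 4-[(5R)-5-(tert-butyldiphenylsilyloxy)octyl]-6,7-dihydro-1-benzofuran
Product: 10 (4R)-4-[(5R)-5-(tert-butyldiphenylsilyloxy)octyl]-4,5,6,7-tetrahydro-1-benzofuran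
Conditions: H2 (50 bar), [Ir(cod)(L)]B[3,5-(CF3)2C6H3]4 (1–2 mol %; L = (R)-4-tert-butyl-2-[2-(di-o-tolylphosphanyl)phenyl]-4,5-dihydrooxazole), CH2Cl2, rt
Reagents that add atoms: none
Why: Iridium N,P-catalysed asymmetric hydrogenation of an unfunctionalised trisubstituted aryl/alkyl olefin, the class of the 1-alkyl-3,4-dihydronaphthalenes, in which the chiral pocket of the catalyst selects the alkene face and sets C4 (future C5) as R while the aromatic furan is left alone at room temperature.

Step 6
Reactants: 10 (4R)-4-[(5R)-5-(tert-butyldiphenylsilyloxy)octyl]-4,5,6,7-tetrahydro-1-benzofuran; 11 N-methoxy-N-methylacetamide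
Product: 13 1-{(4R)-4-[(5R)-5-(tert-butyldiphenylsilyloxy)octyl]-4,5,6,7-tetrahydro-1-benzofuran-2-yl}ethan-1-one, via 2-lithiofuran 12 (not isolated)
Conditions: n-BuLi, THF, −78 to 0 °C; then 11, −78 to 0 °C; aqueous work-up
Reagents that add atoms: n-butyllithium, [Li]CCCC (its lithium stays in 12 only)
Why: α-Metalation of a furan followed by Weinreb ketone synthesis, in which C2–H is the only free α-position and the most acidic C–H, and the N-methoxy-N-methylamide stops the addition at the ketone.

Step 7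
Reactants: 13 the 2-acetyl-tetrahydrobenzofuran; 14 (R)-2-methylpropane-2-sulfinamide
Product: 15 (R,E)-N-[1-{(4R)-4-[(5R)-5-(tert-butyldiphenylsilyloxy)octyl]-4,5,6,7-tetrahydro-1-benzofuran-2-yl}ethylidene]-2-methylpropane-2-sulfinamide
Conditions: Ti(OEt)4 (2.5 equiv), THF, 70 °C
Reagents that add atoms: none
Why: Ti(OEt)4 serves as Lewis acid and water scavenger in the condensation of a methyl ketone with tert-butanesulfinamide, which gives the E-ketimine (sulfinyl group anti to the furyl group) and leaves the sulfur centre untouched.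

Step 8
Reactants: 15 the (R,E)-sulfinyl ketimine
Product: 16 (R)-N-[(1R)-1-{(4R)-4-[(5R)-5-(tert-butyldiphenylsilyloxy)octyl]-4,5,6,7-tetrahydro-1-benzofuran-2-yl}ethyl]-2-methylpropane-2-sulfinamide
Conditions: NaBH4, THF/H2O (98:2), −50 °C
Reagents that add atoms: none
Why: Auxiliary-controlled ketimine reduction, in which NaBH4 reacts through a cyclic transition state with boron held by the sulfinyl oxygen, and for (R)-sulfinyl aryl methyl E-ketimines this brings hydride to the face that gives the R amine carbon (future C2).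

Step 9
Reactants: 16 the (R,R)-sulfinamide
Product: 17 (1R)-1-{(4R)-4-[(5R)-5-(tert-butyldiphenylsilyloxy)octyl]-4,5,6,7-tetrahydro-1-benzofuran-2-yl}ethan-1-amine hydrochloride
Conditions: HCl (4 M in dioxane), MeOH, 0 °C, 30 min; evaporation
Reagents that add atoms: hydrogen chloride, Cl
Why: Acid methanolysis of the S–N bond is fast at 0 °C, does not involve the C–N stereocentre, and the short anhydrous exposure spares the furan and the TBDPS ether.

Step 10
Reactants: 17 the amine hydrochloride
Product: 18 tert-butyl N-[(1R)-1-{(4R)-4-[(5R)-5-(tert-butyldiphenylsilyloxy)octyl]-4,5,6,7-tetrahydro-1-benzofuran-2-yl}ethyl]carbamate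
Conditions: Boc2O, Et3N, CH2Cl2, rt
Reagents that add atoms: di-tert-butyl dicarbonate, CC(C)(C)OC(=O)OC(=O)OC(C)(C)C
Why: Routine N-acylation of a primary amine, with Boc giving the oxidation-stable N–H nucleophile needed in step 11 and later the A(1,3) strain that directs steps 12–14.

Step 11
Reactants: 18 the Boc-protected furylethylamine
Product: 20 tert-butyl (2R,5R)-8a-hydroxy-2-methyl-3-oxo-5-[(5R)-5-(tert-butyldiphenylsilyloxy)octyl]-3,5,6,7,8,8a-hexahydroquinoline-1(2H)-carboxylate (both C8a epimers), via Z-enedione 19 (not isolated)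
Conditions: m-CPBA (1.1–1.2 equiv), CH2Cl2, 0 °C to rt
Reagents that add atoms: 3-chloroperoxybenzoic acid, O=C(OO)c1cccc(Cl)c1
Why: m-CPBA transfers one oxygen atom to the electron-rich trisubstituted furan, and the labile furan epoxide opens to the Z-enedione 19, in which old furan C2 is the C3 ketone, old C7a is the C8a ketone and the old C3–C3a bond has become the C4=C4a alkene. Because this alkene keeps the cis geometry it had in the five-membered ring, the C8a carbonyl lies next to the carbamate N–H, which adds to it in a 6-exo-trig closure that forms the N1–C8a bond and closes ring A as a 3-oxo-4(4a)-ene hemiaminal. The closest known reaction type is the aza-Achmatowicz rearrangement of 5-alkylfurfuryl carbamates and sulfonamides to tertiary 6-hydroxy-dihydropyridin-3-ones, and here the 4- and 5-alkyl groups of the furan are simply tied together as ring B. C8a is the only new stereocentre and needs no control, since both epimers, and any open form 19 left in equilibrium, ionise to one cation in step 12. The step needs chemoselectivity only, which is secured because the furan is the sole oxidisable π system of 18 and the electron-poor enone that results should resist further attack by the peracid. C2 (α to the new ketone) and C5 (γ to it) should keep their configuration because the medium is never basic and the acylated nitrogen disfavours loss of H-2 towards an oxidopyridinium species.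

Step 12
Reactants: 20 the 8a-hydroxy enone (both epimers)
Product: 22 tert-butyl (2R,5R,8aS)-2-methyl-3-oxo-5-[(5R)-5-(tert-butyldiphenylsilyloxy)octyl]-3,5,6,7,8,8a-hexahydroquinoline-1(2H)-carboxylate, via N-acyliminium ion 21 (not isolated)
Conditions: Et3SiH (4 equiv), BF3·OEt2 (2 equiv), CH2Cl2, −78 to −40 °C
Reagents that add atoms: none
Why: Ionic silane reduction of a hemiaminal, in which BF3·OEt2 turns either epimer into the same nearly flat cation 21, whose C2 methyl (pushed out of plane by the Boc group) and C5 chain (pushed out of plane by C4–H) both stand on the top face through A(1,3) strain, so Et3SiH should deliver hydride to C8a from the bottom face and give 8aS with H-8a cis to H-2, as in silane reductions of 6-alkyl aza-Achmatowicz products to 2,6-cis piperidinones.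

Step 13
Reactants: 22 the bicyclic enone
Product: 23 tert-butyl (2R,4aR,5R,8aS)-2-methyl-3-oxo-5-[(5R)-5-(tert-butyldiphenylsilyloxy)octyl]octahydroquinoline-1(2H)-carboxylate
Conditions: H2 (1 atm), Pd/C (10 wt %), EtOAc, rt
Reagents that add atoms: none
Why: Heterogeneous syn-hydrogenation of an enone, in which the Boc group keeps the C2–CH3 and C8a–C8 bonds pseudoaxial on the top face, where the C5 chain also sits, so the C4=C4a bond should bind to palladium through the bottom face and receive H-4a cis to H-8a and H-5 (4aR, cis ring fusion).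

Step 14
Reactants: 23 the cis-fused N-Boc decahydroquinolin-3-one
Product: 24 tert-butyl (2R,3R,4aR,5R,8aS)-3-hydroxy-2-methyl-5-[(5R)-5-(tert-butyldiphenylsilyloxy)octyl]octahydroquinoline-1(2H)-carboxylate
Conditions: NaBH4, MeOH/CH2Cl2, −40 to 0 °C
Reagents that add atoms: none
Why: Borohydride reduction of a ring ketone, in which ring A is a chair with the C2 methyl axial, so the small hydride attacks axially from the bottom face anti to that methyl and should give the equatorial 3R alcohol (cis to the methyl, the C3 epimer of the target), as known for N-acyl-2-methylpiperidin-3-ones.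

Step 15
Reactants: 24 the (3R)-alcohol; 25 (E)-oct-2-enoic acid
Product: 27 tert-butyl (2R,3S,4aR,5R,8aS)-2-methyl-3-[(E)-oct-2-enoyloxy]-5-[(5R)-5-(tert-butyldiphenylsilyloxy)octyl]octahydroquinoline-1(2H)-carboxylate, via oxyphosphonium ion 26 (not isolated)
Conditions: PPh3, DIAD, toluene, 0 °C to rt
Reagents that add atoms: triphenylphosphine, c1ccccc1P(c1ccccc1)c1ccccc1 (its atoms stay in 26 only)
Why: Mitsunobu esterification, in which the octenoate displaces the equatorial oxyphosphonium group of 26 by SN2 from the bottom face, so C3 is inverted to S and the ester is installed in the same step, while the equatorial leaving group has no antiperiplanar hydrogen for E2 elimination.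

Step 16
Reactants: 27 the fully protected target
Product: 28 tert-butyl (2R,3S,4aR,5R,8aS)-5-[(5R)-5-hydroxyoctyl]-2-methyl-3-[(E)-oct-2-enoyloxy]octahydroquinoline-1(2H)-carboxylate
Conditions: Bu4NF, AcOH (1:1), THF, rt to 40 °C
Reagents that add atoms: none
Why: Fluoride cleavage of the Si–O bond, buffered with acetic acid so that the enoate is neither hydrolysed nor deconjugated, and the carbamate is inert.

Step 17
Reactants: 28 the N-Boc hydroxy ester
Product: 29 (2R,3S,4aR,5R,8aS)-5-[(5R)-5-hydroxyoctyl]-2-methyldecahydroquinolin-3-yl (E)-oct-2-enoate (target)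
Conditions: CF3CO2H, CH2Cl2, 0 °C; brief cold aq NaHCO3 work-up
Reagents that add atoms: none
Why: Acidolysis of the tert-butyl carbamate with loss of isobutene and CO2, which leaves the ester, alkene and alcohol untouched, and a short cold neutralisation frees the amine without giving time for O-to-N acyl transfer.

**Compound list**
1 | (R)-1,2-epoxypentane | CCC[C@@H]1CO1 | starting material
2 | allylmagnesium bromide | C=CC[Mg]Br | starting material
3 | (4R)-oct-7-en-4-ol | C=CCC[C@H](O)CCC | intermediate
4 | tert-butyl[(4R)-oct-7-en-4-yloxy]diphenylsilane | C=CCC[C@H](O[Si](c1ccccc1)(c1ccccc1)C(C)(C)C)CCC | intermediate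
5 | 6,7-dihydro-1-benzofuran-4(5H)-one | O=C1CCCc2occc12 | starting material
6 | lithium 6,7-dihydro-1-benzofuran-4-olate | [Li]OC1=CCCc2occc12 | intermediate
7 | 6,7-dihydro-1-benzofuran-4-yl trifluoromethanesulfonate | O=S(=O)(OC1=CCCc2occc12)C(F)(F)F | intermediate
8 | 9-[(5R)-5-(tert-butyldiphenylsilyloxy)octyl]-9-borabicyclo[3.3.1]nonane | C1CC2CCCC(C1)B2CCCC[C@H](O[Si](c1ccccc1)(c1ccccc1)C(C)(C)C)CCC | intermediate
9 | 4-[(5R)-5-(tert-butyldiphenylsilyloxy)octyl]-6,7-dihydro-1-benzofuran | C1(CCCC[C@H](O[Si](c3ccccc3)(c3ccccc3)C(C)(C)C)CCC)=CCCc2occc12 | intermediate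
10 | (4R)-4-[(5R)-5-(tert-butyldiphenylsilyloxy)octyl]-4,5,6,7-tetrahydro-1-benzofuran | c1cc2[C@H](CCCC[C@H](O[Si](c3ccccc3)(c3ccccc3)C(C)(C)C)CCC)CCCc2o1 | intermediate
11 | N-methoxy-N-methylacetamide | CC(=O)N(C)OC | starting material
12 | 2-lithio derivative of 10 | [Li]c1cc2[C@H](CCCC[C@H](O[Si](c3ccccc3)(c3ccccc3)C(C)(C)C)CCC)CCCc2o1 | intermediate
13 | 1-{(4R)-4-[(5R)-5-(tert-butyldiphenylsilyloxy)octyl]-4,5,6,7-tetrahydro-1-benzofuran-2-yl}ethan-1-one | CC(=O)c1cc2[C@H](CCCC[C@H](O[Si](c3ccccc3)(c3ccccc3)C(C)(C)C)CCC)CCCc2o1 | intermediate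
14 | (R)-2-methylpropane-2-sulfinamide | CC(C)(C)[S@](N)=O | starting material
15 | (R,E)-N-sulfinyl ketimine of 13 | CC(C)(C)[S@](/N=C(\C)c1cc2[C@H](CCCC[C@H](O[Si](c3ccccc3)(c3ccccc3)C(C)(C)C)CCC)CCCc2o1)=O | intermediate
16 | (R)-N-[(1R)-1-(furyl)ethyl]-2-methylpropane-2-sulfinamide derived from 15 | CC(C)(C)[S@](N[C@@H](c1cc2[C@H](CCCC[C@H](O[Si](c3ccccc3)(c3ccccc3)C(C)(C)C)CCC)CCCc2o1)C)=O | intermediate
17 | (1R)-1-{(4R)-4-[(5R)-5-(tert-butyldiphenylsilyloxy)octyl]-4,5,6,7-tetrahydro-1-benzofuran-2-yl}ethan-1-amine hydrochloride | Cl.N[C@@H](c1cc2[C@H](CCCC[C@H](O[Si](c3ccccc3)(c3ccccc3)C(C)(C)C)CCC)CCCc2o1)C | intermediate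
18 | tert-butyl N-[(1R)-1-{(4R)-4-[(5R)-5-(tert-butyldiphenylsilyloxy)octyl]-4,5,6,7-tetrahydro-1-benzofuran-2-yl}ethyl]carbamate | CC(C)(C)OC(=O)N[C@@H](c1cc2[C@H](CCCC[C@H](O[Si](c3ccccc3)(c3ccccc3)C(C)(C)C)CCC)CCCc2o1)C | intermediate
19 | tert-butyl [(2R,Z)-4-{(2R)-2-[(5R)-5-(tert-butyldiphenylsilyloxy)octyl]-6-oxocyclohexylidene}-3-oxobutan-2-yl]carbamate | CC(C)(C)OC(=O)N[C@H](C)C(=O)/C=C1\C(=O)CCC[C@H]1CCCC[C@H](O[Si](c1ccccc1)(c1ccccc1)C(C)(C)C)CCC | intermediate
20 | tert-butyl (2R,5R)-8a-hydroxy-2-methyl-3-oxo-5-[(5R)-5-(tert-butyldiphenylsilyloxy)octyl]-3,5,6,7,8,8a-hexahydroquinoline-1(2H)-carboxylate, both C8a epimers | O=C1C=C2[C@H](CCCC[C@H](O[Si](c3ccccc3)(c3ccccc3)C(C)(C)C)CCC)CCCC2(O)N(C(=O)OC(C)(C)C)[C@@H]1C | intermediate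
21 | (2R,5R)-1-(tert-butoxycarbonyl)-2-methyl-3-oxo-5-[(5R)-5-(tert-butyldiphenylsilyloxy)octyl]-2,3,5,6,7,8-hexahydroquinolin-1-ium | O=C1C=C2[C@H](CCCC[C@H](O[Si](c3ccccc3)(c3ccccc3)C(C)(C)C)CCC)CCCC2=[N+](C(=O)OC(C)(C)C)[C@@H]1C | intermediate
22 | tert-butyl (2R,5R,8aS)-2-methyl-3-oxo-5-[(5R)-5-(tert-butyldiphenylsilyloxy)octyl]-3,5,6,7,8,8a-hexahydroquinoline-1(2H)-carboxylate | O=C1C=C2[C@H](CCCC[C@H](O[Si](c3ccccc3)(c3ccccc3)C(C)(C)C)CCC)CCC[C@@H]2N(C(=O)OC(C)(C)C)[C@@H]1C | intermediate
23 | tert-butyl (2R,4aR,5R,8aS)-2-methyl-3-oxo-5-[(5R)-5-(tert-butyldiphenylsilyloxy)octyl]octahydroquinoline-1(2H)-carboxylate | O=C1C[C@@H]2[C@H](CCCC[C@H](O[Si](c3ccccc3)(c3ccccc3)C(C)(C)C)CCC)CCC[C@@H]2N(C(=O)OC(C)(C)C)[C@@H]1C | intermediate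
24 | tert-butyl (2R,3R,4aR,5R,8aS)-3-hydroxy-2-methyl-5-[(5R)-5-(tert-butyldiphenylsilyloxy)octyl]octahydroquinoline-1(2H)-carboxylate | O[C@@H]1C[C@@H]2[C@H](CCCC[C@H](O[Si](c3ccccc3)(c3ccccc3)C(C)(C)C)CCC)CCC[C@@H]2N(C(=O)OC(C)(C)C)[C@@H]1C | intermediate
25 | (E)-oct-2-enoic acid | CCCCC/C=C/C(=O)O | starting material
26 | triphenylphosphonium ether of 24 (oxyphosphonium ion) | c1ccccc1[P+](c1ccccc1)(c1ccccc1)O[C@@H]1C[C@@H]2[C@H](CCCC[C@H](O[Si](c3ccccc3)(c3ccccc3)C(C)(C)C)CCC)CCC[C@@H]2N(C(=O)OC(C)(C)C)[C@@H]1C | intermediate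
27 | tert-butyl (2R,3S,4aR,5R,8aS)-2-methyl-3-[(E)-oct-2-enoyloxy]-5-[(5R)-5-(tert-butyldiphenylsilyloxy)octyl]octahydroquinoline-1(2H)-carboxylate | CCCCC/C=C/C(=O)O[C@H]1C[C@@H]2[C@H](CCCC[C@H](O[Si](c3ccccc3)(c3ccccc3)C(C)(C)C)CCC)CCC[C@@H]2N(C(=O)OC(C)(C)C)[C@@H]1C | intermediate
28 | tert-butyl (2R,3S,4aR,5R,8aS)-5-[(5R)-5-hydroxyoctyl]-2-methyl-3-[(E)-oct-2-enoyloxy]octahydroquinoline-1(2H)-carboxylate | CCCCC/C=C/C(=O)O[C@H]1C[C@@H]2[C@H](CCCC[C@H](O)CCC)CCC[C@@H]2N(C(=O)OC(C)(C)C)[C@@H]1C | intermediate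
29 | (2R,3S,4aR,5R,8aS)-5-[(5R)-5-hydroxyoctyl]-2-methyldecahydroquinolin-3-yl (E)-oct-2-enoate | CCCCC/C=C/C(=O)O[C@H]1C[C@@H]2[C@H](CCCC[C@H](O)CCC)CCC[C@@H]2N[C@@H]1C | target

Total step count: 17.
Longest linear sequence: 16 steps (steps 1, 2 and 4–17, from 1). The branch from 5 joins at step 4.

**Steps most likely to fail**

**Step 5.**
- What may go wrong: the catalyst may discriminate poorly between the faces of a cyclic olefin whose aryl group and ring CH2 are cis. Acid-promoted double-bond migration or dehydrogenation towards the benzofuran may also compete. The C4 epimer differs from 10 only relative to a remote centre, so it could hardly be separated.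
- Fallback (from 4, back at 10): the C5 centre is made by asymmetric conjugate addition and the furan is built afterwards.
  - Alkene 4 is hydroborated with Et2BH to the diethyl(alkyl)borane F1, and boron–zinc exchange with Et2Zn gives the dialkylzinc F2.
  - Cu(OTf)2 with the (R,S,S) BINOL-derived phosphoramidite carrying a bis(1-phenylethyl)amine unit adds one alkyl group of F2 to bought cyclohex-2-enone (O=C1C=CCCC1). This gives the zinc enolate F3, expected to be 3R by analogy with Et2Zn.
  - Allyl acetate and Pd(PPh3)4 in the same flask allylate F3 regiospecifically to the trans-2-allyl-3-alkylcyclohexanone F4.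
  - Ozonolysis (O3, then Me2S) gives the 1,4-keto aldehyde F5.
  - Catalytic p-TsOH in toluene closes the furan (Paal–Knorr synthesis), which removes the allyl-bearing centre and gives 10.

**Step 12.**
- What may go wrong: ionisation of a tertiary hemiaminal deactivated by the enone may be slower than Lewis-acid cleavage of the Boc group. The cation may lose a proton from C8 instead of accepting hydride. Acid-induced dienol formation may erode C5, and the facial bias for hydride may be incomplete.
- Fallback (from 20, back at 23): the proton loss is made deliberate and both ring-fusion hydrogens are delivered on a metal surface.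
  - Compound 20 is dehydrated (pyridinium p-toluenesulfonate, 4 Å sieves, toluene, 50 °C) to the C8=C8a/C4=C4a dienone enecarbamate F6.
  - F6 is nearly planar and carries the C2 methyl and the C5 chain on its top face.
  - Exhaustive hydrogenation (H2, 5 bar, Pd/C, EtOAc) should add hydrogen at C8a and C4a from the bottom face and give 23 directly, replacing steps 12 and 13.

**Step 15.**
- What may go wrong: displacement at a hindered secondary carbon next to the substituted C2 may be slow. Acyl transfer with retention, or elimination towards the C3–C4 alkene, could then take over.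
- Fallback (from 24, back at 27): the redox condensation is replaced by a sulfonate displacement.
  - Alcohol 24 is converted (MsCl, Et3N, CH2Cl2, 0 °C) into the equatorial mesylate F7.
  - F7 is heated with the cesium (E)-oct-2-enoate F8 (made from 25 and Cs2CO3) and 18-crown-6 in toluene at 80–100 °C.
  - The weakly paired carboxylate should attack from the bottom face with inversion and give 27.

**Further compounds**
F1 | step 5 | diethyl[(5R)-5-(tert-butyldiphenylsilyloxy)octyl]borane | CCB(CC)CCCC[C@H](O[Si](c1ccccc1)(c1ccccc1)C(C)(C)C)CCC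
F2 | step 5 | bis[(5R)-5-(tert-butyldiphenylsilyloxy)octyl]zinc | CCC[C@H](CCCC[Zn]CCCC[C@H](O[Si](c1ccccc1)(c1ccccc1)C(C)(C)C)CCC)O[Si](c1ccccc1)(c1ccccc1)C(C)(C)C
F3 | step 5 | alkylzinc (3R)-3-[(5R)-5-(tert-butyldiphenylsilyloxy)octyl]cyclohex-1-en-1-olate | CCC[C@H](CCCC[Zn]OC1=C[C@H](CCCC[C@H](O[Si](c2ccccc2)(c2ccccc2)C(C)(C)C)CCC)CCC1)O[Si](c1ccccc1)(c1ccccc1)C(C)(C)C
F4 | step 5 | (2S,3R)-2-allyl-3-[(5R)-5-(tert-butyldiphenylsilyloxy)octyl]cyclohexan-1-one | O=C1CCC[C@@H](CCCC[C@H](O[Si](c3ccccc3)(c3ccccc3)C(C)(C)C)CCC)[C@@H]1CC=C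
F5 | step 5 | 2-{(1S,2R)-2-[(5R)-5-(tert-butyldiphenylsilyloxy)octyl]-6-oxocyclohexyl}acetaldehyde | O=C1CCC[C@@H](CCCC[C@H](O[Si](c3ccccc3)(c3ccccc3)C(C)(C)C)CCC)[C@@H]1CC=O
F6 | step 12 | tert-butyl (2R,5R)-2-methyl-3-oxo-5-[(5R)-5-(tert-butyldiphenylsilyloxy)octyl]-3,5,6,7-tetrahydroquinoline-1(2H)-carboxylate | O=C1C=C2[C@H](CCCC[C@H](O[Si](c3ccccc3)(c3ccccc3)C(C)(C)C)CCC)CCC=C2N(C(=O)OC(C)(C)C)[C@@H]1C
F7 | step 15 | tert-butyl (2R,3R,4aR,5R,8aS)-3-(methanesulfonyloxy)-2-methyl-5-[(5R)-5-(tert-butyldiphenylsilyloxy)octyl]octahydroquinoline-1(2H)-carboxylate | CS(=O)(=O)O[C@@H]1C[C@@H]2[C@H](CCCC[C@H](O[Si](c3ccccc3)(c3ccccc3)C(C)(C)C)CCC)CCC[C@@H]2N(C(=O)OC(C)(C)C)[C@@H]1C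
F8 | step 15 | cesium (E)-oct-2-enoate | CCCCC/C=C/C(=O)[O-].[Cs+]
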